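**Retrosynthetic overview**
1. Ring A is cut last, at C1–C2 and C4–C5 together (a [3+3] sense), back to a ring-B keto tosylhydrazone (20: C1 as a masked formyl carbon on quaternary C10, ketone at C6) and 3-methylbut-2-enal (C2–C3–C4).
2. Enabling feature: the C1–C10–C5–C6(=O) array of ring B. C1 and C5 are 1,3-related across quaternary C10, C5 is α to the C6 oxygen, and C1 can be carried as an aldehyde, so a diazo umpolung joins C1 to the formyl carbon C2 and the C5 enolate then closes onto C4.
3. Ring B is made first, from an arene: asymmetric Birch reductive methylation of a benzamide sets C10, keeps the C6 oxygen as an enol ether and leaves C8=C9 with its methyl group and side chain in place; ring A is formed second, in the key step.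
4. The (E)-allylic alcohol of the side chain is built before the key step by zirconium-catalysed carboalumination of a terminal alkyne.
5. After the key step: C2 reduction and inversion, deconjugative C7 hydroxylation of the linear dienolate, C6 reduction, acylations, desilylation.

Key step: step 13

Assumption: in step 5 the (S)-auxiliary is taken to give the (S)-configured quaternary carbon of 11 (C10 of the target), by analogy with other 2-alkylbenzamides of this auxiliary; if the sense is reversed, the (R)-auxiliary is used and nothing else changes.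
Remark: ring carbons are numbered as in the labdane skeleton (C1–C10, side chain C11–C15); β is the face of the C10 methyl group.

**Step 1**
Reactants: 1 2,3-dimethylbenzoyl chloride; 2 (S)-2-(methoxymethyl)pyrrolidine
Product: 3 (2,3-dimethylphenyl)[(2S)-2-(methoxymethyl)pyrrolidin-1-yl]methanone
Conditions: Et3N, CH2Cl2, 0 °C to rt
Reagents that add atoms: none
Why: N-acylation of the secondary amine by the acid chloride installs the chiral auxiliary needed for the later reductive alkylation.

**Step 2**
Reactants: 3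
Product: 5 (5-hydroxy-2,3-dimethylphenyl)[(2S)-2-(methoxymethyl)pyrrolidin-1-yl]methanone, via pinacol boronate 4 (not isolated)
Conditions: B2pin2, [Ir(OMe)(cod)]2 (cat.), 4,4'-di-tert-butyl-2,2'-bipyridine, THF, 80 °C; then 30% H2O2, aq. NaOH, 0 °C
Reagents that add atoms: hydrogen peroxide OO
Why: Iridium-catalysed C–H borylation is sterically controlled and should go to C5, the only ring C–H without an ortho substituent, and oxidation of the C–B bond then gives the phenol.

**Step 3**
Reactants: 5
Product: 6 (5-methoxy-2,3-dimethylphenyl)[(2S)-2-(methoxymethyl)pyrrolidin-1-yl]methanone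
Conditions: MeI, K2CO3, acetone, reflux
Reagents that add atoms: iodomethane CI
Why: Williamson O-methylation of the phenoxide gives the aryl methyl ether that later becomes the C6 enol ether.

**Step 4**
Reactants: 6; 7 (2-bromoethoxy)(tert-butyl)dimethylsilane
Product: 9 [2-(3-{[tert-butyl(dimethyl)silyl]oxy}propyl)-5-methoxy-3-methylphenyl][(2S)-2-(methoxymethyl)pyrrolidin-1-yl]methanone, via benzylic lithium compound 8 (not isolated)
Conditions: LiN(i-Pr)2, THF, −78 °C; then 7, −78 °C to rt
Reagents that add atoms: none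
Why: Lateral lithiation of a tertiary benzamide takes place at the ortho methyl group (the anion is conjugated with the amide, unlike that of the C3 methyl), and SN2 alkylation then extends it to the C11–C13 chain.

**Step 5**
Reactants: 9
Product: 11 [(1S)-2-(3-{[tert-butyl(dimethyl)silyl]oxy}propyl)-5-methoxy-1,3-dimethylcyclohexa-2,5-dien-1-yl][(2S)-2-(methoxymethyl)pyrrolidin-1-yl]methanone, via potassium amide enolate 10 (not isolated)
Conditions: K, NH3(l)/THF, t-BuOH (1 equiv), −78 °C; then MeI, −78 °C; NH4Cl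
Reagents that add atoms: iodomethane CI
Why: Schultz-type Birch reduction–alkylation: the carboxamide directs 1,4-reduction to the ipso and para carbons, and the resulting amide enolate 10 should be methylated on the face dictated by the prolinol-derived auxiliary, which sets the quaternary stereocentre (C10).

**Step 6**
Reactants: 11
Product: 12 [(1S)-2-(3-hydroxypropyl)-5-methoxy-1,3-dimethylcyclohexa-2,5-dien-1-yl][(2S)-2-(methoxymethyl)pyrrolidin-1-yl]methanone
Conditions: Bu4NF, THF, 0 °C to rt
Reagents that add atoms: none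
Why: Fluoride cleaves the primary silyl ether under basic conditions that leave the acid-labile methyl enol ether intact.

**Step 7**
Reactants: 12
Product: 13 [(1S)-5-methoxy-1,3-dimethyl-2-(3-oxopropyl)cyclohexa-2,5-dien-1-yl][(2S)-2-(methoxymethyl)pyrrolidin-1-yl]methanone
Conditions: Dess–Martin periodinane, pyridine, CH2Cl2, 0 °C
Reagents that add atoms: none
Why: Dess–Martin oxidation of the primary alcohol should stop at the aldehyde, and the pyridine buffer protects the enol ether from hydrolysis.

**Step 8**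
Reactants: 13
Product: 14 [(1S)-2-(but-3-yn-1-yl)-5-methoxy-1,3-dimethylcyclohexa-2,5-dien-1-yl][(2S)-2-(methoxymethyl)pyrrolidin-1-yl]methanone
Conditions: dimethyl (1-diazo-2-oxopropyl)phosphonate, K2CO3, MeOH, 0 °C to rt
Reagents that add atoms: dimethyl (1-diazo-2-oxopropyl)phosphonate COP(=O)(OC)C(=[N+]=[N-])C(C)=O
Why: Ohira–Bestmann (Seyferth–Gilbert) homologation converts the aldehyde into the terminal alkyne under mild carbonate conditions that the amide and the enol ether tolerate.

**Step 9**
Reactants: 14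
Product: 16 [(1S)-2-[(3E)-5-hydroxy-3-methylpent-3-en-1-yl]-5-methoxy-1,3-dimethylcyclohexa-2,5-dien-1-yl][(2S)-2-(methoxymethyl)pyrrolidin-1-yl]methanone, via alkenylalane 15 (not isolated)
Conditions: Me3Al, Cp2ZrCl2 (cat.), CH2Cl2, 0 °C to rt; then (CH2O)n, THF, rt; aq. Rochelle salt
Reagents that add atoms: trimethylaluminium C[Al](C)C; formaldehyde (as paraformaldehyde) C=O
Why: Negishi zirconium-catalysed carboalumination adds methyl and aluminium syn across the terminal alkyne (methyl to the internal carbon), and hydroxymethylation of the alkenylalane with retention fixes the E trisubstituted double bond.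

**Step 10**
Reactants: 16
Product: 17 [(1S)-5-methoxy-1,3-dimethyl-2-[(3E)-3-methyl-5-{[tri(propan-2-yl)silyl]oxy}pent-3-en-1-yl]cyclohexa-2,5-dien-1-yl][(2S)-2-(methoxymethyl)pyrrolidin-1-yl]methanone
Conditions: i-Pr3SiCl, imidazole, DMF, rt
Reagents that add atoms: chlorotri(propan-2-yl)silane CC(C)[Si](Cl)(C(C)C)C(C)C
Why: Silylation of the primary allylic alcohol gives a robust silyl ether that should survive the base, hydride and acylation steps that follow.

**Step 11**
Reactants: 17
Product: 18 (1S)-5-methoxy-1,3-dimethyl-2-[(3E)-3-methyl-5-{[tri(propan-2-yl)silyl]oxy}pent-3-en-1-yl]cyclohexa-2,5-diene-1-carbaldehyde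
Conditions: Cp2Zr(H)Cl, THF, rt; aq. NaHCO3 work-up
Reagents that add atoms: none
Why: Schwartz reagent reduces the tertiary amide to the aldehyde oxidation level and stops there because the carbonyl group is regenerated only on work-up; the auxiliary is released and the hindered alkenes should not be hydrozirconated.

**Step 12**
Reactants: 18
Product: 20 N'-[(E)-{(1S)-1,3-dimethyl-5-oxo-2-[(3E)-3-methyl-5-{[tri(propan-2-yl)silyl]oxy}pent-3-en-1-yl]cyclohex-2-en-1-yl}methylidene]-4-methylbenzenesulfonohydrazide, via enol ether tosylhydrazone 19 (not isolated)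
Conditions: TsNHNH2, THF, rt; then aq. oxalic acid, THF, 0 °C
Reagents that add atoms: 4-methylbenzenesulfonohydrazide Cc1ccc(S(=O)(=O)NN)cc1; water O
Why: The non-enolisable aldehyde condenses with tosylhydrazide first, and mild acid hydrolysis of the enol ether then unmasks the C6 ketone without moving the C8=C9 double bond, so a free keto aldehyde and its aldol chemistry are avoided.

**Step 13**
Reactants: 20; 21 3-methylbut-2-enal
Product: 25 15-{[tri(propan-2-yl)silyl]oxy}labda-7,13E-diene-2,6-dione (5α-H, 9α-H, 10β-methyl), via sodium salt 22 (not isolated), via diazoalkane 23 (not isolated), via enone 24 (not isolated)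
Conditions: NaH (1.0 equiv), THF, 0 °C; then 21 (1.5 equiv), BnEt3NCl (cat.), 1,4-dioxane, 90 °C; then t-BuOK (0.3 equiv), t-BuOH, 40 °C; AcOH
Reagents that add atoms: none
Why: Proposed new method: heating sodium salt 22 expels sulfinate (Bamford–Stevens) to give the neopentyl-type diazoalkane 23, whose nucleophilic carbon C1 adds to the formyl carbon C2 of 21 and, after 1,2-hydride shift with loss of N2, gives enone 24, so that two aldehyde-derived (electrophilic) carbons are joined by polarity reversal of one of them. The closest known reaction type is the base-mediated coupling of tosylhydrazones with aldehydes to ketones (diazoalkane insertion into the formyl C–H bond), known mainly for aryl aldehydes and not in tandem with a ring closure, followed by a Michael addition of the dimedone type onto a mesityl-oxide-like acceptor. tert-Butoxide then equilibrates the enolates of the C6 ketone, and the C5 enolate adds to C4 of the β,β-dimethyl enone, which forms the quaternary carbon and closes ring A in the 6-(enolexo)-endo-trig mode. C5 is set under thermodynamic control: it is epimerisable next to the C6 carbonyl and the Michael addition is reversible, so cis- and trans-fused adducts and both enone isomers should funnel into the trans-fused (5α-H) decalin with the conjugated C7=C8 double bond and the C9 chain equatorial, relative to the fixed C10 centre. The step needs 1,2-addition of 23 to the aldehyde of 21 instead of dipolar cycloaddition to its C=C bond or carbene formation, which the β,β-dimethyl substitution of 21, the absence of hydrogen on C10 and the excess of aldehyde should secure. It also needs closure at C5 and not at C9 of the extended dienolate, which the strain of a product with three contiguous quaternary carbons (C4, C9, C10) should secure under reversible conditions.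

**Step 14**
Reactants: 25
Product: 26 2β-hydroxy-15-{[tri(propan-2-yl)silyl]oxy}labda-7,13E-dien-6-one
Conditions: NaBH4, MeOH/CH2Cl2 (1:1), −78 to −40 °C
Reagents that add atoms: none
Why: NaBH4 at low temperature reduces the saturated C2 ketone faster than the conjugated C6 enone, and hydride should add from the α face, away from the syn-axial C10 and C4β methyl groups, to give the axial 2β-alcohol.

**Step 15**
Reactants: 26
Product: 29 2α-hydroxy-15-{[tri(propan-2-yl)silyl]oxy}labda-7,13E-dien-6-one, via triflate 27 (not isolated), via nitrite ester 28 (not isolated)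
Conditions: Tf2O, pyridine, CH2Cl2, −20 °C; then Bu4NNO2, toluene, rt; aq. work-up
Reagents that add atoms: tetrabutylammonium nitrite CCCC[N+](CCCC)(CCCC)CCCC.[O-]N=O
Why: Lattrell–Dax inversion: nitrite displaces the axial triflate in an SN2 reaction from the unhindered α face and the nitrite ester is hydrolysed on work-up, which should give the equatorial 2α-alcohol.

**Step 16**
Reactants: 29
Product: 31 2α,7α-dihydroxy-15-{[tri(propan-2-yl)silyl]oxy}labda-8,13E-dien-6-one, via dipotassium dienolate 30 (not isolated)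
Conditions: KN(SiMe3)2 (1.95 equiv), THF, −78 to 0 °C; then 3-phenyl-2-(phenylsulfonyl)oxaziridine, −78 °C; AcOH
Reagents that add atoms: 3-phenyl-2-(phenylsulfonyl)oxaziridine O=S(=O)(N1OC1c1ccccc1)c1ccccc1
Why: The thermodynamic linear dienolate (γ-deprotonation at C9, equilibrated through the slight excess of enone) should be hydroxylated by the Davis oxaziridine at its α-carbon C7 from the α face, opposite the C10 and C4β methyl groups, as in deconjugative α-alkylation of steroidal 3,5-dienolates; this restores C8=C9 and sets 7α-OH.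

**Step 17**
Reactants: 31
Product: 32 2α,7α-diacetoxy-15-{[tri(propan-2-yl)silyl]oxy}labda-8,13E-dien-6-one
Conditions: Ac2O, pyridine, DMAP (cat.), CH2Cl2, 0 °C to rt
Reagents that add atoms: acetic anhydride CC(=O)OC(C)=O
Why: DMAP-catalysed acetylation installs both acetates at once and caps the α-ketol before it can isomerise.

**Step 18**
Reactants: 32
Product: 33 2α,7α-diacetoxy-15-{[tri(propan-2-yl)silyl]oxy}labda-8,13E-dien-6β-ol
Conditions: NaBH4, CeCl3·7H2O, MeOH, −78 °C
Reagents that add atoms: none
Why: Luche reduction: hydride should attack the C6 ketone from the α face because the β face is blocked by the syn-axial C10 and C4β methyl groups, giving the axial 6β-alcohol, while the cerium salt suppresses enolisation toward C7.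

**Step 19**
Reactants: 33; 34 3-methylbutanoyl chloride
Product: 35 2α,7α-diacetoxy-6β-(3-methylbutanoyloxy)-15-{[tri(propan-2-yl)silyl]oxy}labda-8,13E-diene
Conditions: pyridine, DMAP, CH2Cl2, 40 °C
Reagents that add atoms: none
Why: DMAP-catalysed acylation of the hindered axial 6β-hydroxyl, the only free hydroxyl group, installs the 3-methylbutanoate.

**Step 20**
Reactants: 35
Product: 36 2α,7α-diacetoxy-6β-(3-methylbutanoyloxy)labda-8,13E-dien-15-ol (CNP0257091.1)
Conditions: HF·pyridine, pyridine/THF, 0 °C to rt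
Reagents that add atoms: none
Why: Buffered fluoride cleaves the primary allylic silyl ether and should leave the three esters untouched and unmigrated.

**Compound list**
1 | 2,3-dimethylbenzoyl chloride | Cc1cccc(C(=O)Cl)c1C | starting material
2 | (S)-2-(methoxymethyl)pyrrolidine | COC[C@@H]1CCCN1 | starting material
3 | (2,3-dimethylphenyl)[(2S)-2-(methoxymethyl)pyrrolidin-1-yl]methanone | Cc1cccc(C(=O)N2CCC[C@H]2COC)c1C | intermediate
4 | [2,3-dimethyl-5-(4,4,5,5-tetramethyl-1,3,2-dioxaborolan-2-yl)phenyl][(2S)-2-(methoxymethyl)pyrrolidin-1-yl]methanone | Cc1cc(B2OC(C)(C)C(C)(C)O2)cc(C(=O)N2CCC[C@H]2COC)c1C | intermediate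
5 | (5-hydroxy-2,3-dimethylphenyl)[(2S)-2-(methoxymethyl)pyrrolidin-1-yl]methanone | Cc1cc(O)cc(C(=O)N2CCC[C@H]2COC)c1C | intermediate
6 | (5-methoxy-2,3-dimethylphenyl)[(2S)-2-(methoxymethyl)pyrrolidin-1-yl]methanone | COc1cc(C)c(C)c(C(=O)N2CCC[C@H]2COC)c1 | intermediate
7 | (2-bromoethoxy)(tert-butyl)dimethylsilane | BrCCO[Si](C)(C)C(C)(C)C | starting material
8 | [2-(lithiomethyl)-5-methoxy-3-methylphenyl][(2S)-2-(methoxymethyl)pyrrolidin-1-yl]methanone | [Li]Cc1c(C)cc(OC)cc1C(=O)N1CCC[C@H]1COC | intermediate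
9 | [2-(3-{[tert-butyl(dimethyl)silyl]oxy}propyl)-5-methoxy-3-methylphenyl][(2S)-2-(methoxymethyl)pyrrolidin-1-yl]methanone | COc1cc(C)c(CCCO[Si](C)(C)C(C)(C)C)c(C(=O)N2CCC[C@H]2COC)c1 | intermediate
10 | potassium enolate of the 1,4-dihydrobenzamide from 9 (exocyclic C=C(OK)N at the former ipso carbon) | [K+].[O-]C(N1CCC[C@H]1COC)=C1C=C(OC)CC(C)=C1CCCO[Si](C)(C)C(C)(C)C | intermediate
11 | [(1S)-2-(3-{[tert-butyl(dimethyl)silyl]oxy}propyl)-5-methoxy-1,3-dimethylcyclohexa-2,5-dien-1-yl][(2S)-2-(methoxymethyl)pyrrolidin-1-yl]methanone | C[C@]1(C(=O)N2CCC[C@H]2COC)C=C(OC)CC(C)=C1CCCO[Si](C)(C)C(C)(C)C | intermediate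
12 | [(1S)-2-(3-hydroxypropyl)-5-methoxy-1,3-dimethylcyclohexa-2,5-dien-1-yl][(2S)-2-(methoxymethyl)pyrrolidin-1-yl]methanone | C[C@]1(C(=O)N2CCC[C@H]2COC)C=C(OC)CC(C)=C1CCCO | intermediate
13 | [(1S)-5-methoxy-1,3-dimethyl-2-(3-oxopropyl)cyclohexa-2,5-dien-1-yl][(2S)-2-(methoxymethyl)pyrrolidin-1-yl]methanone | C[C@]1(C(=O)N2CCC[C@H]2COC)C=C(OC)CC(C)=C1CCC=O | intermediate
14 | [(1S)-2-(but-3-yn-1-yl)-5-methoxy-1,3-dimethylcyclohexa-2,5-dien-1-yl][(2S)-2-(methoxymethyl)pyrrolidin-1-yl]methanone | C[C@]1(C(=O)N2CCC[C@H]2COC)C=C(OC)CC(C)=C1CCC#C | intermediate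
15 | (E)-alkenyl(dimethyl)alane from syn-methylalumination of 14 | C[C@]1(C(=O)N2CCC[C@H]2COC)C=C(OC)CC(C)=C1CC/C(C)=C/[Al](C)C | intermediate
16 | [(1S)-2-[(3E)-5-hydroxy-3-methylpent-3-en-1-yl]-5-methoxy-1,3-dimethylcyclohexa-2,5-dien-1-yl][(2S)-2-(methoxymethyl)pyrrolidin-1-yl]methanone | C[C@]1(C(=O)N2CCC[C@H]2COC)C=C(OC)CC(C)=C1CC/C(C)=C/CO | intermediate
17 | [(1S)-5-methoxy-1,3-dimethyl-2-[(3E)-3-methyl-5-{[tri(propan-2-yl)silyl]oxy}pent-3-en-1-yl]cyclohexa-2,5-dien-1-yl][(2S)-2-(methoxymethyl)pyrrolidin-1-yl]methanone | C[C@]1(C(=O)N2CCC[C@H]2COC)C=C(OC)CC(C)=C1CC/C(C)=C/CO[Si](C(C)C)(C(C)C)C(C)C | intermediate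
18 | (1S)-5-methoxy-1,3-dimethyl-2-[(3E)-3-methyl-5-{[tri(propan-2-yl)silyl]oxy}pent-3-en-1-yl]cyclohexa-2,5-diene-1-carbaldehyde | C[C@]1(C=O)C=C(OC)CC(C)=C1CC/C(C)=C/CO[Si](C(C)C)(C(C)C)C(C)C | intermediate
19 | (E)-N-tosylhydrazone of aldehyde 18 (enol ether retained) | C[C@]1(/C=N/NS(=O)(=O)c2ccc(C)cc2)C=C(OC)CC(C)=C1CC/C(C)=C/CO[Si](C(C)C)(C(C)C)C(C)C | intermediate
20 | N'-[(E)-{(1S)-1,3-dimethyl-5-oxo-2-[(3E)-3-methyl-5-{[tri(propan-2-yl)silyl]oxy}pent-3-en-1-yl]cyclohex-2-en-1-yl}methylidene]-4-methylbenzenesulfonohydrazide | C[C@]1(/C=N/NS(=O)(=O)c2ccc(C)cc2)CC(=O)CC(C)=C1CC/C(C)=C/CO[Si](C(C)C)(C(C)C)C(C)C | intermediate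
21 | 3-methylbut-2-enal | CC(C)=CC=O | starting material
22 | sodium salt of tosylhydrazone 20 (N-anion) | [Na+].C[C@]1(/C=N/[N-]S(=O)(=O)c2ccc(C)cc2)CC(=O)CC(C)=C1CC/C(C)=C/CO[Si](C(C)C)(C(C)C)C(C)C | intermediate
23 | diazoalkane: 5-(diazomethyl)-3,5-dimethyl-4-[(3E)-3-methyl-5-{[tri(propan-2-yl)silyl]oxy}pent-3-en-1-yl]cyclohex-3-en-1-one (quaternary carbon as in 20) | C[C@]1(C=[N+]=[N-])CC(=O)CC(C)=C1CC/C(C)=C/CO[Si](C(C)C)(C(C)C)C(C)C | intermediate
24 | enone: 3,5-dimethyl-5-(4-methyl-2-oxopent-3-en-1-yl)-4-[(3E)-3-methyl-5-{[tri(propan-2-yl)silyl]oxy}pent-3-en-1-yl]cyclohex-3-en-1-one (quaternary carbon as in 20) | C[C@]1(CC(=O)C=C(C)C)CC(=O)CC(C)=C1CC/C(C)=C/CO[Si](C(C)C)(C(C)C)C(C)C | intermediate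
25 | 15-{[tri(propan-2-yl)silyl]oxy}labda-7,13E-diene-2,6-dione (5α-H, 9α-H, 10β-methyl) | O=C1CC(C)(C)[C@@H]2C(=O)C=C(C)[C@H](CC/C(C)=C/CO[Si](C(C)C)(C(C)C)C(C)C)[C@@]2(C)C1 | intermediate
26 | 2β-hydroxy-15-{[tri(propan-2-yl)silyl]oxy}labda-7,13E-dien-6-one | O[C@@H]1CC(C)(C)[C@@H]2C(=O)C=C(C)[C@H](CC/C(C)=C/CO[Si](C(C)C)(C(C)C)C(C)C)[C@@]2(C)C1 | intermediate
27 | 2β-trifluoromethanesulfonate of 26 | O=S(=O)(O[C@@H]1CC(C)(C)[C@@H]2C(=O)C=C(C)[C@H](CC/C(C)=C/CO[Si](C(C)C)(C(C)C)C(C)C)[C@@]2(C)C1)C(F)(F)F | intermediate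
28 | 2α-nitrite ester (inverted at C2) | O=NO[C@H]1CC(C)(C)[C@@H]2C(=O)C=C(C)[C@H](CC/C(C)=C/CO[Si](C(C)C)(C(C)C)C(C)C)[C@@]2(C)C1 | intermediate
29 | 2α-hydroxy-15-{[tri(propan-2-yl)silyl]oxy}labda-7,13E-dien-6-one | O[C@H]1CC(C)(C)[C@@H]2C(=O)C=C(C)[C@H](CC/C(C)=C/CO[Si](C(C)C)(C(C)C)C(C)C)[C@@]2(C)C1 | intermediate
30 | dipotassium salt of 29 (C2 alkoxide, linear C6 dienolate over C6=C7 and C8=C9) | [K+].[K+].[O-][C@H]1CC(C)(C)[C@@H]2C([O-])=CC(C)=C(CC/C(C)=C/CO[Si](C(C)C)(C(C)C)C(C)C)[C@@]2(C)C1 | intermediate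
31 | 2α,7α-dihydroxy-15-{[tri(propan-2-yl)silyl]oxy}labda-8,13E-dien-6-one | O[C@H]1CC(C)(C)[C@@H]2C(=O)[C@@H](O)C(C)=C(CC/C(C)=C/CO[Si](C(C)C)(C(C)C)C(C)C)[C@@]2(C)C1 | intermediate
32 | 2α,7α-diacetoxy-15-{[tri(propan-2-yl)silyl]oxy}labda-8,13E-dien-6-one | CC(=O)O[C@H]1CC(C)(C)[C@@H]2C(=O)[C@@H](OC(C)=O)C(C)=C(CC/C(C)=C/CO[Si](C(C)C)(C(C)C)C(C)C)[C@@]2(C)C1 | intermediate
33 | 2α,7α-diacetoxy-15-{[tri(propan-2-yl)silyl]oxy}labda-8,13E-dien-6β-ol | CC(=O)O[C@H]1CC(C)(C)[C@@H]2[C@H](O)[C@@H](OC(C)=O)C(C)=C(CC/C(C)=C/CO[Si](C(C)C)(C(C)C)C(C)C)[C@@]2(C)C1 | intermediate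
34 | 3-methylbutanoyl chloride | CC(C)CC(=O)Cl | starting material
35 | 2α,7α-diacetoxy-6β-(3-methylbutanoyloxy)-15-{[tri(propan-2-yl)silyl]oxy}labda-8,13E-diene | CC(=O)O[C@H]1CC(C)(C)[C@@H]2[C@H](OC(=O)CC(C)C)[C@@H](OC(C)=O)C(C)=C(CC/C(C)=C/CO[Si](C(C)C)(C(C)C)C(C)C)[C@@]2(C)C1 | intermediate
36 | 2α,7α-diacetoxy-6β-(3-methylbutanoyloxy)labda-8,13E-dien-15-ol (CNP0257091.1) | CC(=O)O[C@H]1CC(C)(C)[C@@H]2[C@H](OC(=O)CC(C)C)[C@@H](OC(C)=O)C(C)=C(CC/C(C)=C/CO)[C@@]2(C)C1 | target

**Step count and risks**
Total step count: 20. Longest linear sequence: 20 steps (1 to 36); all other inputs are commercial.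

Most likely to fail:

1. Step 13 (Proposed new method). What may go wrong: loss of N2 from 23 to a carbene before it is trapped (1,2-vinyl shift, ring expansion), dipolar cycloaddition or aldol condensation with 21, or ring closure through C9 of the extended dienolate. Fallback with known chemistry, setting out from 18: Horner–Wittig olefination of 18 with the lithium derivative of (1-methoxy-3-methylbut-2-en-1-yl)diphenylphosphine oxide F1 (one step from commercial 1,1-dimethoxy-3-methylbut-2-ene and chlorodiphenylphosphine), followed by KH-induced elimination, should give the bis-enol ether 2-methoxydiene F2. Aqueous oxalic acid hydrolyses both enol ethers to enone 24, which is isolated here, and t-BuOK in t-BuOH closes ring A by the same reversible Michael addition; the fallback comes back to the route at 25.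

2. Step 5. What may go wrong: poor facial selectivity in the methylation of the reductively formed potassium enolate for this substitution pattern, or over-reduction. Fallback, setting out from 9: the Birch reduction is quenched with NH4Cl to give the 1,4-dihydrobenzamide F3 (C–H at the future C10, either epimer); the amide enolate is then formed separately with LiN(i-Pr)2 in THF at −78 °C and methylated with MeI. This lithium enolate is a different aggregate with its own, often higher or opposite, facial bias (the auxiliary enantiomer is chosen to match); the fallback comes back at 11.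

3. Step 15. What may go wrong: E2 elimination of the axial triflate toward C1 or C3 instead of substitution. Fallback, setting out from 26: thermodynamic epimerisation of the carbinol by reversible dehydrogenation and re-hydrogenation with (C5Ph5)Ru(CO)2Cl and catalytic t-BuOK in toluene at rt. The equatorial 2α-alcohol is favoured because it removes two syn-axial methyl/hydroxyl interactions; hydrogen transfer to the enone is the risk to watch. This fallback makes no new compound and comes back at 29.

**Further compounds**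
F1 | step 13 | (1-methoxy-3-methylbut-2-en-1-yl)diphenylphosphine oxide | COC(C=C(C)C)P(=O)(c1ccccc1)c1ccccc1
F2 | step 13 | (R)-bis-enol ether of 24 (ring 5-methoxy-2,5-diene retained, side arm C1H=C2(OMe)–C3H=C4Me2, E/Z mixture at C1=C2) | C[C@]1(C=C(OC)C=C(C)C)C=C(OC)CC(C)=C1CC/C(C)=C/CO[Si](C(C)C)(C(C)C)C(C)C
F3 | step 5 | [2-(3-{[tert-butyl(dimethyl)silyl]oxy}propyl)-5-methoxy-3-methylcyclohexa-2,5-dien-1-yl][(2S)-2-(methoxymethyl)pyrrolidin-1-yl]methanone (either epimer at ring C1) | COC1=CC(C(=O)N2CCC[C@H]2COC)C(CCCO[Si](C)(C)C(C)(C)C)=C(C)C1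
F0 | step 15 | none | none
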